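**Strategy.** Agrimol B is cut at both diarylmethane CH2 bridges into the central ring B, (S)-2-methylbutanoylphloroglucinol, and two identical wing ketones (rings A and C), joined at the end through wing Mannich bases. Ring B is built on one feature: its acyl-bearing carbon C1 adjoins the oxygen-bearing carbon C2, so the ketone carbon and the C2 oxygen can both come from (S)-2-methylbutanoic acid. A 3,5-bis(benzyloxy)benzyne, set free by fluoride from a 2-silylaryl triflate whose silicon sits between OTf and OBn, inserts into the acid C–O bond and forms the aryl C–O and aryl C–C(=O) bonds in one operation, without Lewis acid, so the stereocentre is carried intact.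

Key step: step 4

Remark on numbering: ring B numbering is used for 8, 10, 11 and 12. C1 carries silicon and later the acyl group, C2 carries OTf and later the new OH, C4 and C6 carry the benzyloxy groups, and C3 and C5 are the CH positions that are bridged at the end.

Remark on the wings: each wing has its O-methyl group on the most hindered, chelated hydroxyl, between the butanoyl and C-methyl groups. It is therefore introduced only after the other two hydroxyls are benzylated. The wings are activated as Mannich bases because free hydroxymethyl-phloroglucinols self-condense.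

**Step 1**
Reactants: 1 3,5-bis(benzyloxy)phenol
Product: 2 3,5-bis(benzyloxy)phenyl N-isopropylcarbamate
Conditions: i-PrNCO, Et3N (cat.), CH2Cl2, rt
Reagents that add atoms: isopropyl isocyanate, CC(C)N=C=O
Why: Base-catalysed addition of the phenol O–H across the isocyanate (carbamoylation) installs a strong ortho-metalation director that can later be removed under mild E1cB conditions.

**Step 2**
Reactants: 2 3,5-bis(benzyloxy)phenyl N-isopropylcarbamate
Product: 6 3,5-bis(benzyloxy)-2-(trimethylsilyl)phenyl N-isopropylcarbamate, via N-TBS carbamate 3 (not isolated), via aryllithium 4 (not isolated), via N-TBS C-TMS carbamate 5 (not isolated)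
Conditions: TBSOTf, TMEDA, Et2O, 0 °C to rt; n-BuLi, TMEDA, −78 °C; TMSCl, −78 °C to rt; aq NaHSO4
Reagents that add atoms: chlorotrimethylsilane, C[Si](C)(C)Cl; tert-butyldimethylsilyl triflate, CC(C)(C)[Si](C)(C)OS(=O)(=O)C(F)(F)F (silyl group present only in 3, 4, 5); n-butyllithium, [Li]CCCC (lithium present only in 4)
Why: Directed ortho-metalation, in which transient N-silylation keeps the carbamate from collapsing to isocyanate, the O-carbamate and the adjacent benzyloxy group jointly steer n-BuLi to the C–H between them (the two such positions are equivalent, and −78 °C suppresses benzylic deprotonation), TMSCl traps the aryllithium, and the acidic work-up removes the N-silyl group.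

**Step 3**
Reactants: 6 3,5-bis(benzyloxy)-2-(trimethylsilyl)phenyl N-isopropylcarbamate
Product: 8 3,5-bis(benzyloxy)-2-(trimethylsilyl)phenyl trifluoromethanesulfonate, via silylphenol 7 (not isolated)
Conditions: DBU, Et2NH, MeCN, 40 °C; then PhNTf2, rt
Reagents that add atoms: N-phenylbis(trifluoromethanesulfonimide), O=S(=O)(N(c1ccccc1)S(=O)(=O)C(F)(F)F)C(F)(F)F
Why: E1cB carbamate cleavage (the expelled isocyanate is scavenged by Et2NH) followed by O-sulfonylation of the released phenoxide in the same flask, under conditions too mild to protodesilylate the arene.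

**Step 4**
Reactants: 8 3,5-bis(benzyloxy)-2-(trimethylsilyl)phenyl trifluoromethanesulfonate; 9 (S)-2-methylbutanoic acid
Product: 11 (S)-1-[2,4-bis(benzyloxy)-6-hydroxyphenyl]-2-methylbutan-1-one, via aryne 10 (not isolated)
Conditions: CsF (4 equiv), THF (dilute), 125 °C, sealed vessel
Reagents that add atoms: none
Why: Fluoride strips the silyl group from C1 and triflate leaves C2, giving aryne 10; the carboxylate of 9 bonds through oxygen to C2, and the carbanion left at C1 swings onto the neighbouring ester carbonyl via a four-centre transition state, so that the acyl group migrates from O to C and the phenoxide of 11 is expelled. The closest known reaction type is exactly this one, the CsF-induced insertion of arynes from 2-silylaryl triflates into the C–O bond of carboxylic acids (O-arylation followed by an anionic Fries-type shift), for which hot dilute THF is chosen because it favours the intramolecular shift over protonation of the aryl anion. The step closes no ring and creates no stereocentre; the (S) centre of 9 is a passenger, and it should hold because no acylium ion, ketene or Lewis acid intervenes and the ketone is born as an electron-rich phenoxide that is reluctant to enolise. The selectivity required is regiochemical, and it is secured by the benzyloxy group on C6, whose inductive pull distorts the C1–C2 triple bond so that nucleophiles attack the remote carbon C2 and charge accumulates at C1 beside the ether; the ketone therefore ends up flanked by OBn and OH. Arynes of this 3,5-dialkoxy type are known to obey the same rule in acyl-alkylation with β-keto esters, which likewise depends on the aryl anion closing on a carbonyl group.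

**Step 5**
Reactants: 11 (S)-1-[2,4-bis(benzyloxy)-6-hydroxyphenyl]-2-methylbutan-1-one
Product: 12 (S)-2-methyl-1-(2,4,6-trihydroxyphenyl)butan-1-one
Conditions: H2 (1 atm), 10% Pd/C, EtOAc–MeOH, rt
Reagents that add atoms: none
Why: Catalytic hydrogenolysis of both benzyl aryl ethers, under neutral conditions that should leave the chelated electron-rich aryl ketone unreduced and the α-stereocentre untouched.

**Step 6**
Reactants: 13 2,4,6-trihydroxytoluene; 14 butanoyl chloride
Product: 15 1-(2,4,6-trihydroxy-3-methylphenyl)butan-1-one
Conditions: AlCl3 (4 equiv), PhNO2, 65 °C; then ice/aq HCl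
Reagents that add atoms: none
Why: Friedel–Crafts C-acylation, in which the two free ring positions of 13 are equivalent and the first acyl group deactivates the ring, so a single monoketone is expected.

**Step 7**
Reactants: 15 1-(2,4,6-trihydroxy-3-methylphenyl)butan-1-one
Product: 16 1-[4,6-bis(benzyloxy)-2-hydroxy-3-methylphenyl]butan-1-one
Conditions: BnBr (2.05 equiv), K2CO3, acetone, reflux
Reagents that add atoms: benzyl bromide, BrCc1ccccc1
Why: Williamson etherification under partial-alkylation control, in which the para 4-OH and the less hindered ortho 6-OH react while the 2-OH stays free, because the 3-methyl group presses it into a strong hydrogen bond with the ketone and it is shielded on both sides.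

**Step 8**
Reactants: 16 1-[4,6-bis(benzyloxy)-2-hydroxy-3-methylphenyl]butan-1-one
Product: 17 1-[4,6-bis(benzyloxy)-2-methoxy-3-methylphenyl]butan-1-one
Conditions: MeI (3 equiv), K2CO3, DMF, 40 °C
Reagents that add atoms: iodomethane, CI
Why: Williamson O-methylation of the only remaining phenol, which needs excess MeI and a warm dipolar aprotic solvent to break the chelate but should strongly favour O- over C-alkylation there.

**Step 9**
Reactants: 17 1-[4,6-bis(benzyloxy)-2-methoxy-3-methylphenyl]butan-1-one
Product: 18 1-(4,6-dihydroxy-2-methoxy-3-methylphenyl)butan-1-one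
Conditions: H2 (1 atm), 10% Pd/C, EtOAc–MeOH, rt
Reagents that add atoms: none
Why: Catalytic hydrogenolysis removes both benzyl ethers and leaves the methyl ether and the aryl ketone in place, giving the wing ketone with its only free ring carbon between two hydroxyls.

**Step 10**
Reactants: 18 1-(4,6-dihydroxy-2-methoxy-3-methylphenyl)butan-1-one
Product: 19 1-{3-[(dimethylamino)methyl]-2,4-dihydroxy-6-methoxy-5-methylphenyl}butan-1-one
Conditions: Eschenmoser's salt (Me2N=CH2 I, 1.05 equiv), CH2Cl2–MeCN, 0 °C to rt; aq NaHCO3
Reagents that add atoms: dimethyl(methylidene)ammonium iodide, C[N+](C)=C.[I-]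
Why: Mannich aminomethylation by a preformed iminium salt at the single unsubstituted, doubly hydroxyl-activated ring carbon, which avoids free formaldehyde and so avoids self-bridging of the wing.

**Step 11**
Reactants: 12 (S)-2-methyl-1-(2,4,6-trihydroxyphenyl)butan-1-one (1 equiv); 19 1-{3-[(dimethylamino)methyl]-2,4-dihydroxy-6-methoxy-5-methylphenyl}butan-1-one (2.1 equiv)
Product: 22 Agrimol B, via o-quinone methide 20 (not isolated), via mono-bridged dimer 21 (not isolated)
Conditions: 1,4-dioxane, 100 °C, N2 sweep; dilute aq HCl wash
Reagents that add atoms: none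
Why: Thermal loss of dimethylamine from the phenolic Mannich base gives o-quinone methide 20, which is taken up in turn by C3 and C5 of 12 through conjugate addition and rearomatisation (the known Mannich-base route to methylene-bridged acylphloroglucinols), and since 19 has no free ring carbon and 12 has exactly two, the trimer is the end point.

**Compound list**
1 | 3,5-bis(benzyloxy)phenol | Oc1cc(OCc2ccccc2)cc(OCc2ccccc2)c1 | starting material
2 | 3,5-bis(benzyloxy)phenyl N-isopropylcarbamate | CC(C)NC(=O)Oc1cc(OCc2ccccc2)cc(OCc2ccccc2)c1 | intermediate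
3 | 3,5-bis(benzyloxy)phenyl N-(tert-butyldimethylsilyl)-N-isopropylcarbamate, not isolated | CC(C)N(C(=O)Oc1cc(OCc2ccccc2)cc(OCc2ccccc2)c1)[Si](C)(C)C(C)(C)C | intermediate
4 | 2-lithio derivative of 3, not isolated | [Li]c1c(OC(=O)N(C(C)C)[Si](C)(C)C(C)(C)C)cc(OCc2ccccc2)cc1OCc1ccccc1 | intermediate
5 | 3,5-bis(benzyloxy)-2-(trimethylsilyl)phenyl N-(tert-butyldimethylsilyl)-N-isopropylcarbamate, not isolated | C[Si](C)(C)c1c(OC(=O)N(C(C)C)[Si](C)(C)C(C)(C)C)cc(OCc2ccccc2)cc1OCc1ccccc1 | intermediate
6 | 3,5-bis(benzyloxy)-2-(trimethylsilyl)phenyl N-isopropylcarbamate | C[Si](C)(C)c1c(OC(=O)NC(C)C)cc(OCc2ccccc2)cc1OCc1ccccc1 | intermediate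
7 | 3,5-bis(benzyloxy)-2-(trimethylsilyl)phenol, not isolated | C[Si](C)(C)c1c(O)cc(OCc2ccccc2)cc1OCc1ccccc1 | intermediate
8 | 3,5-bis(benzyloxy)-2-(trimethylsilyl)phenyl trifluoromethanesulfonate | C[Si](C)(C)c1c(OS(=O)(=O)C(F)(F)F)cc(OCc2ccccc2)cc1OCc1ccccc1 | intermediate
9 | (S)-2-methylbutanoic acid | CC[C@H](C)C(=O)O | starting material
10 | 3,5-bis(benzyloxy)benzyne (1,2-didehydro-3,5-bis(benzyloxy)benzene), not isolated | C1#CC(OCc2ccccc2)=CC(OCc2ccccc2)=C1 | intermediate
11 | (S)-1-[2,4-bis(benzyloxy)-6-hydroxyphenyl]-2-methylbutan-1-one | CC[C@H](C)C(=O)c1c(O)cc(OCc2ccccc2)cc1OCc1ccccc1 | intermediate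
12 | (S)-2-methyl-1-(2,4,6-trihydroxyphenyl)butan-1-one | CC[C@H](C)C(=O)c1c(O)cc(O)cc1O | intermediate
13 | 2,4,6-trihydroxytoluene | Cc1c(O)cc(O)cc1O | starting material
14 | butanoyl chloride | CCCC(=O)Cl | starting material
15 | 1-(2,4,6-trihydroxy-3-methylphenyl)butan-1-one | CCCC(=O)c1c(O)cc(O)c(C)c1O | intermediate
16 | 1-[4,6-bis(benzyloxy)-2-hydroxy-3-methylphenyl]butan-1-one | CCCC(=O)c1c(O)c(C)c(OCc2ccccc2)cc1OCc1ccccc1 | intermediate
17 | 1-[4,6-bis(benzyloxy)-2-methoxy-3-methylphenyl]butan-1-one | CCCC(=O)c1c(OC)c(C)c(OCc2ccccc2)cc1OCc1ccccc1 | intermediate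
18 | 1-(4,6-dihydroxy-2-methoxy-3-methylphenyl)butan-1-one | CCCC(=O)c1c(O)cc(O)c(C)c1OC | intermediate
19 | 1-{3-[(dimethylamino)methyl]-2,4-dihydroxy-6-methoxy-5-methylphenyl}butan-1-one | CCCC(=O)c1c(O)c(CN(C)C)c(O)c(C)c1OC | intermediate
20 | 4-butanoyl-5-hydroxy-3-methoxy-2-methyl-6-methylidenecyclohexa-2,4-dien-1-one (wing o-quinone methide), not isolated | CCCC(=O)C1=C(O)C(=C)C(=O)C(C)=C1OC | intermediate
21 | (S)-1-{3-[(3-butanoyl-2,6-dihydroxy-4-methoxy-5-methylphenyl)methyl]-2,4,6-trihydroxyphenyl}-2-methylbutan-1-one, not isolated | CC[C@H](C)C(=O)c1c(O)cc(O)c(Cc2c(O)c(C)c(OC)c(C(=O)CCC)c2O)c1O | intermediate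
22 | Agrimol B, (S)-1-{3,5-bis[(3-butanoyl-2,6-dihydroxy-4-methoxy-5-methylphenyl)methyl]-2,4,6-trihydroxyphenyl}-2-methylbutan-1-one | CCCC(=O)c1c(O)c(Cc2c(O)c(Cc3c(O)c(C)c(OC)c(C(=O)CCC)c3O)c(O)c(C(=O)[C@@H](C)CC)c2O)c(O)c(C)c1OC | target

Total step count: 11.

Longest linear sequence: 6 steps (steps 1–5 then 11, or steps 6–10 then 11).

**Steps most likely to fail**

1. **Step 4.**
   - Risk: the aryl anion may pick up a proton (from bifluoride or adventitious water) before the acyl group shifts, so that plain O-arylation takes over. Long heating with fluoride could also erode the α-stereocentre.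
   - Fallback: the same ortho-metalated aryl ester is reached without an aryne and at low temperature. The fallback sets out from 2. Lithiation as in step 2 (through 3 and 4) is quenched with I2 in place of TMSCl.
   - This should give the N-silylated iodocarbamate F1 and, after the acidic work-up, 3,5-bis(benzyloxy)-2-iodophenyl N-isopropylcarbamate F2.
   - DBU/Et2NH in MeCN then frees 3,5-bis(benzyloxy)-2-iodophenol F3. DCC/DMAP esterification with 9 gives 3,5-bis(benzyloxy)-2-iodophenyl (S)-2-methylbutanoate F4.
   - Iodine–lithium exchange with n-BuLi in THF at −95 °C produces the ortho-lithiated ester F5. Its exchange-triggered anionic Fries-type O-to-C acyl shift and an NH4Cl quench bring the sequence back to the route at 11.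

2. **Step 11.**
   - Risk: the quinone methide may be released faster than it is captured. Bridges already formed may exchange under the amine-basic conditions (retro-addition, or ipso attack on a second Mannich base). The second alkylation may also stall, so that scrambling and incomplete bridging compete.
   - Fallback: the roles of electrophile and nucleophile are exchanged. The fallback sets out from 12, which with two equivalents of Eschenmoser's salt should give (S)-1-{3,5-bis[(dimethylamino)methyl]-2,4,6-trihydroxyphenyl}-2-methylbutan-1-one F6.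
   - Heating F6 with 18 (2.2 equiv) in dioxane lets the wing attack through its single free carbon. The reaction passes through the mono-bridged Mannich base F7 and returns to the route at 22.

3. **Step 7.**
   - Risk: poor discrimination between the two ortho hydroxyls, over-alkylation, and C-benzylation at the free ring carbon may all lower the supply of the correctly masked wing.
   - Fallback: selective deprotection replaces selective protection. The fallback sets out from 15, which is exhaustively benzylated (excess BnBr, K2CO3, DMF) to 1-[2,4,6-tris(benzyloxy)-3-methylphenyl]butan-1-one F8.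
   - One equivalent of BCl3 in CH2Cl2 at −78 °C then performs a carbonyl-chelation-directed mono-debenzylation. This should prefer the doubly flanked, out-of-plane 2-O-benzyl group, and the sequence rejoins the route at 16.

**Further compounds**
F1 | step 4 | 3,5-bis(benzyloxy)-2-iodophenyl N-(tert-butyldimethylsilyl)-N-isopropylcarbamate | CC(C)N(C(=O)Oc1cc(OCc2ccccc2)cc(OCc2ccccc2)c1I)[Si](C)(C)C(C)(C)C
F2 | step 4 | 3,5-bis(benzyloxy)-2-iodophenyl N-isopropylcarbamate | CC(C)NC(=O)Oc1cc(OCc2ccccc2)cc(OCc2ccccc2)c1I
F3 | step 4 | 3,5-bis(benzyloxy)-2-iodophenol | Oc1cc(OCc2ccccc2)cc(OCc2ccccc2)c1I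
F4 | step 4 | 3,5-bis(benzyloxy)-2-iodophenyl (S)-2-methylbutanoate | CC[C@H](C)C(=O)Oc1cc(OCc2ccccc2)cc(OCc2ccccc2)c1I
F5 | step 4 | 3,5-bis(benzyloxy)-2-lithiophenyl (S)-2-methylbutanoate | [Li]c1c(OC(=O)[C@@H](C)CC)cc(OCc2ccccc2)cc1OCc1ccccc1
F6 | step 11 | (S)-1-{3,5-bis[(dimethylamino)methyl]-2,4,6-trihydroxyphenyl}-2-methylbutan-1-one | CC[C@H](C)C(=O)c1c(O)c(CN(C)C)c(O)c(CN(C)C)c1O
F7 | step 11 | (S)-1-{3-[(3-butanoyl-2,6-dihydroxy-4-methoxy-5-methylphenyl)methyl]-5-[(dimethylamino)methyl]-2,4,6-trihydroxyphenyl}-2-methylbutan-1-one | CC[C@H](C)C(=O)c1c(O)c(CN(C)C)c(O)c(Cc2c(O)c(C)c(OC)c(C(=O)CCC)c2O)c1O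
F8 | step 7 | 1-[2,4,6-tris(benzyloxy)-3-methylphenyl]butan-1-one | CCCC(=O)c1c(OCc2ccccc2)c(C)c(OCc2ccccc2)cc1OCc1ccccc1
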